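**Retrosynthetic overview**

- The bromochloride end is made last from the terminal Me2C=CH alkene (Shi epoxide, bromide opening, 1,2-bromine shift with chloride capture). Before that, the side-chain tertiary allylic carbinol is made from a primary boronic ester and (R)-but-3-en-2-yl carbamate by lithiation–borylation.
- Key disconnection: the bond between ring carbon C3 of the 7-oxabicyclo[2.2.1]heptane and the first CH2 of the halogenated chain. A tertiary C3 radical, made by hydrogen-atom transfer to an exocyclic C3=CH2 (which becomes the C3 methyl), adds to acrolein.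
- Enabling feature: C3 is a ring carbon of the oxanorbornane, flanked by bridgehead C4–H and by C2 with an endo substituent. Its exo face (syn to the O7 bridge) is open and its endo face is covered by the C5–C6 bridge, so the acceptor enters exo and the new methyl ends endo.
- Ring order: the only ring-forming event is the enantioselective Diels–Alder dearomatization of 2-methylfuran (gives O7, C1, C6, C5, C4) with an allenoate (gives C2, C3); the C5=C6 bond is then saturated.

Key step: step 3

Remark: the catalyst antipode in step 1 is assumed to be the one that delivers the (1S,2S,4R) adduct; if the sense of induction is the opposite, the mirror-image catalyst is used. Locants of the bicycle: O7 bridge, C1 methyl-bearing bridgehead, C2 side-chain carbon, C3 quaternary carbon, C4 hydrogen-bearing bridgehead.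

**Route**

Step 1
Reactants: 1 2-methylfuran; 2 ethyl buta-2,3-dienoate
Product: 3 ethyl (1S,2S,4R)-1-methyl-3-methylidene-7-oxabicyclo[2.2.1]hept-5-ene-2-carboxylate (ester endo)
Conditions: (R)-1-(2-methylphenyl)-3,3-diphenyltetrahydropyrrolo[1,2-c][1,3,2]oxazaborole (20 mol %), AlBr3 (16 mol %), CH2Cl2, −78 to −40 °C
Reagents that add atoms: none
Why: Chiral oxazaborolidinium-catalysed Diels–Alder dearomatization of the furan across the activated C2=C3 bond of the allenoate; the unsubstituted furan C5 (larger HOMO coefficient) bonds to the central allene carbon so the ester carbon sits next to the methyl bridgehead, the endo transition state puts the ester endo at C2, and the catalyst shields one face of the bound ester, which sets C1, C2 and C4 together.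

Step 2
Reactants: 3 ethyl (1S,2S,4R)-1-methyl-3-methylidene-7-oxabicyclo[2.2.1]hept-5-ene-2-carboxylate
Product: 4 ethyl (1S,2S,4R)-1-methyl-3-methylidene-7-oxabicyclo[2.2.1]heptane-2-carboxylate
Conditions: KO2CN=NCO2K, AcOH, MeOH/CH2Cl2, 0 °C to rt
Reagents that add atoms: none
Why: Diimide reduction transfers H2 in a concerted syn fashion much faster to the strained norbornene-type C5=C6 bond than to the 1,1-disubstituted exocyclic alkene; this also stops cycloreversion of the furan adduct and touches no stereocenter.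

Step 3
Reactants: 4 ethyl (1S,2S,4R)-1-methyl-3-methylidene-7-oxabicyclo[2.2.1]heptane-2-carboxylate; 5 acrolein
Product: 6 ethyl (1S,2S,3S,4R)-1,3-dimethyl-3-(3-oxopropyl)-7-oxabicyclo[2.2.1]heptane-2-carboxylate
Conditions: Fe(acac)3 (30 mol %), PhSiH3, acrolein (3 equiv), EtOH/(CH2OH)2, 40–60 °C, sealed vessel
Reagents that add atoms: none
Why: An iron hydride formed from Fe(acac)3 and PhSiH3 transfers a hydrogen atom to the terminal CH2 of the exocyclic alkene (Markovnikov), which creates the C3 methyl group and a tertiary C3 radical; this radical adds to the CH2 terminus of acrolein (Giese addition), and the α-formyl radical is reduced by divalent iron to the enolate and protonated by ethanol, which returns trivalent iron. The closest known reaction type is the iron-catalysed hydrogen-atom-transfer reductive olefin cross-coupling of 1,1-disubstituted alkenes with enones and enals, a standard way to build quaternary carbons. No ring is closed in this step. The new quaternary stereocenter C3 is set by the substrate: the planar radical is approached on the exo face, syn to the O7 bridge, because the endo face is screened by the C5–C6 ethano bridge and by the endo ester on C2, so the incoming chain ends exo and the new methyl endo. The step needs hydrogen-atom transfer to a single alkene and radical trapping faster than reduction or hydrogen back-transfer towards the conjugated ester; the first is secured because 4 holds only one C=C bond, the second by the excess of acceptor.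

Step 4
Reactants: 6 ethyl (1S,2S,3S,4R)-1,3-dimethyl-3-(3-oxopropyl)-7-oxabicyclo[2.2.1]heptane-2-carboxylate
Product: 7 ethyl (1S,2S,3S,4R)-1,3-dimethyl-3-(4-methylpent-3-en-1-yl)-7-oxabicyclo[2.2.1]heptane-2-carboxylate
Conditions: i-PrPPh3I, n-BuLi, THF, 0 °C; then 6, −78 to 0 °C
Reagents that add atoms: isopropyltriphenylphosphonium iodide, CC(C)[P+](c1ccccc1)(c1ccccc1)c1ccccc1.[I-]
Why: Wittig olefination of the aldehyde with the unstabilised isopropylidene ylide gives the trisubstituted alkene while the hindered ester is left alone; no stereocenter is formed.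

Step 5
Reactants: 7 ethyl (1S,2S,3S,4R)-1,3-dimethyl-3-(4-methylpent-3-en-1-yl)-7-oxabicyclo[2.2.1]heptane-2-carboxylate
Product: 8 (1S,2S,3S,4R)-1,3-dimethyl-3-(4-methylpent-3-en-1-yl)-7-oxabicyclo[2.2.1]heptane-2-carbaldehyde
Conditions: i-Bu2AlH, CH2Cl2, −78 °C; aqueous Rochelle salt
Reagents that add atoms: none
Why: Partial hydride reduction of the ester stops at the aluminium hemiacetal at −78 °C and releases the aldehyde on work-up; the conditions are not basic, so C2 is not epimerised.

Step 6
Reactants: 8 (1S,2S,3S,4R)-1,3-dimethyl-3-(4-methylpent-3-en-1-yl)-7-oxabicyclo[2.2.1]heptane-2-carbaldehyde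
Product: 9 (1S,2S,3S,4R)-2-ethenyl-1,3-dimethyl-3-(4-methylpent-3-en-1-yl)-7-oxabicyclo[2.2.1]heptane
Conditions: Ph3PCH3Br, KN(SiMe3)2, THF, 0 °C; then 8, −78 to 0 °C
Reagents that add atoms: methyltriphenylphosphonium bromide, C[P+](c1ccccc1)(c1ccccc1)c1ccccc1.[Br-]
Why: Wittig methylenation; fast addition of the ylide at low temperature to the α-branched aldehyde should outrun enolisation, so the C2 configuration is kept.

Step 7
Reactants: 9 (1S,2S,3S,4R)-2-ethenyl-1,3-dimethyl-3-(4-methylpent-3-en-1-yl)-7-oxabicyclo[2.2.1]heptane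
Product: 10 2-{2-[(1S,2S,3S,4R)-1,3-dimethyl-3-(4-methylpent-3-en-1-yl)-7-oxabicyclo[2.2.1]heptan-2-yl]ethyl}-4,4,5,5-tetramethyl-1,3,2-dioxaborolane
Conditions: [Ir(cod)Cl]2 (1.5 mol %), dppm (3 mol %), pinacolborane, CH2Cl2, rt
Reagents that add atoms: pinacolborane, CC1(C)OBOC1(C)C
Why: Iridium-catalysed anti-Markovnikov hydroboration is selective for the monosubstituted alkene over the trisubstituted one and forms no stereocenter.

Step 8
Reactants: 11 (R)-but-3-en-2-ol
Product: 12 (R)-but-3-en-2-yl N,N-di(propan-2-yl)carbamate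
Conditions: i-Pr2NCOCl, Et3N, CH2Cl2, reflux
Reagents that add atoms: N,N-diisopropylcarbamoyl chloride, CC(C)N(C(C)C)C(Cl)=O
Why: O-Carbamoylation of the secondary allylic alcohol by acyl substitution; the stereocenter is not involved.

Step 9
Reactants: 10 2-{2-[(1S,2S,3S,4R)-1,3-dimethyl-3-(4-methylpent-3-en-1-yl)-7-oxabicyclo[2.2.1]heptan-2-yl]ethyl}-4,4,5,5-tetramethyl-1,3,2-dioxaborolane; 12 (R)-but-3-en-2-yl N,N-di(propan-2-yl)carbamate
Product: 16 (3S)-5-[(1S,2S,3S,4R)-1,3-dimethyl-3-(4-methylpent-3-en-1-yl)-7-oxabicyclo[2.2.1]heptan-2-yl]-3-methylpent-1-en-3-ol, via lithiated carbamate 13 (not isolated), via boronate complex 14 (not isolated), via tertiary boronic ester 15 (not isolated)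
Conditions: 12 (1.3 equiv), s-BuLi, TMEDA, Et2O, −78 °C; then 10, −78 °C to rt; then NaOH, H2O2, THF, 0 °C
Reagents that add atoms: hydrogen peroxide, OO
Why: Lithiation–borylation: α-lithiation of the allylic carbamate with retention, boron-ate formation with retention, stereospecific 1,2-metallate rearrangement with inversion and oxidation with retention convert the (R)-carbamate into the (S)-tertiary allylic alcohol, so the side-chain carbinol center is set by the reagent.

Step 10
Reactants: 16 (3S)-5-[(1S,2S,3S,4R)-1,3-dimethyl-3-(4-methylpent-3-en-1-yl)-7-oxabicyclo[2.2.1]heptan-2-yl]-3-methylpent-1-en-3-ol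
Product: 17 (3S)-5-[(1S,2S,3S,4R)-3-{2-[(2R)-3,3-dimethyloxiran-2-yl]ethyl}-1,3-dimethyl-7-oxabicyclo[2.2.1]heptan-2-yl]-3-methylpent-1-en-3-ol
Conditions: D-fructose-derived Shi ketone (30 mol %), Oxone (KHSO5), K2CO3, Bu4NHSO4, MeCN/dimethoxymethane/aqueous buffer pH 10.5, 0 °C
Reagents that add atoms: potassium peroxymonosulfate, OOS(=O)(=O)[O-].[K+]
Why: Shi asymmetric epoxidation: the chiral dioxirane epoxidises the electron-rich trisubstituted alkene through a spiro transition state to give the (R)-epoxide under reagent control, and the monosubstituted vinyl group is too slow to compete.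

Step 11
Reactants: 17 (3S)-5-[(1S,2S,3S,4R)-3-{2-[(2R)-3,3-dimethyloxiran-2-yl]ethyl}-1,3-dimethyl-7-oxabicyclo[2.2.1]heptan-2-yl]-3-methylpent-1-en-3-ol
Product: 18 (3S)-5-[(1S,2S,3S,4R)-3-[(3R)-4-bromo-3-hydroxy-4-methylpentyl]-1,3-dimethyl-7-oxabicyclo[2.2.1]heptan-2-yl]-3-methylpent-1-en-3-ol
Conditions: MgBr2·OEt2, Et2O, −20 °C; aqueous work-up
Reagents that add atoms: magnesium bromide, [Mg+2].[Br-].[Br-]
Why: Lewis-acid-assisted epoxide opening in which bromide attacks the tertiary carbon (Markovnikov, borderline SN1), so the secondary C–O bond and its (R) configuration are kept; the non-protic conditions spare the tertiary allylic alcohol.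

Step 12
Reactants: 18 (3S)-5-[(1S,2S,3S,4R)-3-[(3R)-4-bromo-3-hydroxy-4-methylpentyl]-1,3-dimethyl-7-oxabicyclo[2.2.1]heptan-2-yl]-3-methylpent-1-en-3-ol
Product: 21 (3S)-5-[(1S,2S,3S,4R)-3-[(3S)-3-bromo-4-chloro-4-methylpentyl]-1,3-dimethyl-7-oxabicyclo[2.2.1]heptan-2-yl]-3-methylpent-1-en-3-ol, via secondary triflate 19 (not isolated), via bromonium triflate 20 (not isolated)
Conditions: Tf2O (1.05 equiv), 2,6-lutidine, CH2Cl2, −78 °C; then Bu4NCl (excess), −78 to 0 °C
Reagents that add atoms: tetrabutylammonium chloride, CCCC[N+](CCCC)(CCCC)CCCC.[Cl-]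
Why: Neighbouring-group participation: the tertiary bromine displaces the secondary triflate from the rear to give a bromonium ion (inversion at the secondary carbon), and chloride opens it at the tertiary carbon to give the (S)-bromide and the tertiary chloride; the hindered tertiary allylic alcohol should not be triflated at −78 °C with one equivalent of anhydride.

**Compound list**

1 | 2-methylfuran | Cc1ccco1 | starting material
2 | ethyl buta-2,3-dienoate | C=C=CC(=O)OCC | starting material
3 | ethyl (1S,2S,4R)-1-methyl-3-methylidene-7-oxabicyclo[2.2.1]hept-5-ene-2-carboxylate | CCOC(=O)[C@H]1C(=C)[C@H]2C=C[C@]1(C)O2 | intermediate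
4 | ethyl (1S,2S,4R)-1-methyl-3-methylidene-7-oxabicyclo[2.2.1]heptane-2-carboxylate | CCOC(=O)[C@H]1C(=C)[C@H]2CC[C@]1(C)O2 | intermediate
5 | acrolein | C=CC=O | starting material
6 | ethyl (1S,2S,3S,4R)-1,3-dimethyl-3-(3-oxopropyl)-7-oxabicyclo[2.2.1]heptane-2-carboxylate | CCOC(=O)[C@H]1[C@](C)(CCC=O)[C@H]2CC[C@]1(C)O2 | intermediate
7 | ethyl (1S,2S,3S,4R)-1,3-dimethyl-3-(4-methylpent-3-en-1-yl)-7-oxabicyclo[2.2.1]heptane-2-carboxylate | CCOC(=O)[C@H]1[C@](C)(CCC=C(C)C)[C@H]2CC[C@]1(C)O2 | intermediate
8 | (1S,2S,3S,4R)-1,3-dimethyl-3-(4-methylpent-3-en-1-yl)-7-oxabicyclo[2.2.1]heptane-2-carbaldehyde | O=C[C@H]1[C@](C)(CCC=C(C)C)[C@H]2CC[C@]1(C)O2 | intermediate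
9 | (1S,2S,3S,4R)-2-ethenyl-1,3-dimethyl-3-(4-methylpent-3-en-1-yl)-7-oxabicyclo[2.2.1]heptane | C=C[C@H]1[C@](C)(CCC=C(C)C)[C@H]2CC[C@]1(C)O2 | intermediate
10 | 2-{2-[(1S,2S,3S,4R)-1,3-dimethyl-3-(4-methylpent-3-en-1-yl)-7-oxabicyclo[2.2.1]heptan-2-yl]ethyl}-4,4,5,5-tetramethyl-1,3,2-dioxaborolane | CC1(C)OB(CC[C@H]2[C@](C)(CCC=C(C)C)[C@H]3CC[C@]2(C)O3)OC1(C)C | intermediate
11 | (R)-but-3-en-2-ol | C=C[C@@H](C)O | starting material
12 | (R)-but-3-en-2-yl N,N-di(propan-2-yl)carbamate | C=C[C@@H](C)OC(=O)N(C(C)C)C(C)C | intermediate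
13 | (R)-2-lithiobut-3-en-2-yl N,N-di(propan-2-yl)carbamate (lithium in the place of the carbinol hydrogen) | C=C[C@@]([Li])(C)OC(=O)N(C(C)C)C(C)C | intermediate
14 | lithium boronate complex of 13 and 10 (boron in the place of lithium, retention) | [Li+].C=C[C@@]([B-]1(CC[C@H]2[C@](C)(CCC=C(C)C)[C@H]3CC[C@]2(C)O3)OC(C)(C)C(C)(C)O1)(C)OC(=O)N(C(C)C)C(C)C | intermediate
15 | (R)-configured tertiary allylic pinacol boronic ester (alkyl group migrated to carbon with inversion) | C=C[C@](B1OC(C)(C)C(C)(C)O1)(C)CC[C@H]2[C@](C)(CCC=C(C)C)[C@H]3CC[C@]2(C)O3 | intermediate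
16 | (3S)-5-[(1S,2S,3S,4R)-1,3-dimethyl-3-(4-methylpent-3-en-1-yl)-7-oxabicyclo[2.2.1]heptan-2-yl]-3-methylpent-1-en-3-ol | C=C[C@@](C)(O)CC[C@H]1[C@](C)(CCC=C(C)C)[C@H]2CC[C@]1(C)O2 | intermediate
17 | (3S)-5-[(1S,2S,3S,4R)-3-{2-[(2R)-3,3-dimethyloxiran-2-yl]ethyl}-1,3-dimethyl-7-oxabicyclo[2.2.1]heptan-2-yl]-3-methylpent-1-en-3-ol | C=C[C@@](C)(O)CC[C@H]1[C@](C)(CC[C@H]3OC3(C)C)[C@H]2CC[C@]1(C)O2 | intermediate
18 | (3S)-5-[(1S,2S,3S,4R)-3-[(3R)-4-bromo-3-hydroxy-4-methylpentyl]-1,3-dimethyl-7-oxabicyclo[2.2.1]heptan-2-yl]-3-methylpent-1-en-3-ol | C=C[C@@](C)(O)CC[C@H]1[C@](C)(CC[C@@H](O)C(C)(C)Br)[C@H]2CC[C@]1(C)O2 | intermediate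
19 | secondary trifluoromethanesulfonate of 18 (configuration unchanged) | C=C[C@@](C)(O)CC[C@H]1[C@](C)(CC[C@@H](OS(=O)(=O)C(F)(F)F)C(C)(C)Br)[C@H]2CC[C@]1(C)O2 | intermediate
20 | bromonium trifluoromethanesulfonate (bromine bridging the former carbinol carbon, inverted, and the CMe2 carbon) | C=C[C@@](C)(O)CC[C@H]1[C@](C)(CC[C@@H]3[Br+]C3(C)C)[C@H]2CC[C@]1(C)O2.[O-]S(=O)(=O)C(F)(F)F | intermediate
21 | (3S)-5-[(1S,2S,3S,4R)-3-[(3S)-3-bromo-4-chloro-4-methylpentyl]-1,3-dimethyl-7-oxabicyclo[2.2.1]heptan-2-yl]-3-methylpent-1-en-3-ol | C=C[C@@](C)(O)CC[C@H]1[C@](C)(CC[C@H](Br)C(C)(C)Cl)[C@H]2CC[C@]1(C)O2 | target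

**Step count and risks**

Total step count: 12. Longest linear sequence: 11 (steps 1–7 and 9–12; step 8 is a side branch).

Steps most likely to fail:

1. Step 1. What may go wrong: weak facial and endo/exo discrimination in a reversible furan cycloaddition, cycloreversion on warming, or conjugate (Friedel–Crafts-type) alkylation of the furan instead of cycloaddition. Fallback: setting out from 1 (with 2), an uncatalysed or ZnI2-promoted Diels–Alder reaction should give the racemic endo adduct F1. A hydrolase kinetic resolution (for example pig liver esterase, aqueous buffer) chosen to hydrolyse the unwanted enantiomer then turns that enantiomer into the acid F2, which is removed by basic extraction. The unreacted ester is 3, where the route is rejoined.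

2. Step 12. What may go wrong: loss of regio- and stereochemical fidelity through direct chloride attack on the triflate, proton loss from the bromonium ion, or activation of the tertiary allylic alcohol. Fallback: setting out from 17, the epoxide is opened with Et2AlCl (CH2Cl2, −78 °C) at the tertiary carbon to give the chlorohydrin F3 with the secondary alcohol configuration kept. An Appel bromination (PPh3, CBr4, CH2Cl2) then replaces the secondary hydroxyl by bromide with inversion in a direct SN2 step and arrives at 21.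

3. Step 9. What may go wrong: borylation at the γ-terminus of the lithiated allyl carbamate or partial loss of configuration, giving the wrong constitution or eroded purity at the carbinol center. Fallback: setting out from 9, hydroboration of the vinyl group with 9-BBN gives the B-alkyl-9-BBN F4. Suzuki–Miyaura coupling of F4 with (E)-3-iodobut-2-en-1-ol (Pd(dppf)Cl2, aqueous K3PO4, THF/DMF) should give the (E)-allylic alcohol F5. Sharpless asymmetric epoxidation (Ti(OiPr)4, L-(+)-diethyl tartrate, t-BuOOH, −20 °C) gives the (2S,3S)-epoxy alcohol F6. Iodination (I2, PPh3, imidazole) gives the epoxy iodide F7, and reductive opening with zinc dust in AcOH/EtOH transposes it to the tertiary allylic alcohol 16, where the route is rejoined.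

Further compounds
F1 | step 1 | racemic ethyl 1-methyl-3-methylidene-7-oxabicyclo[2.2.1]hept-5-ene-2-carboxylate, endo ester (3 and its mirror image) | CCOC(=O)[C@H]1C(=C)[C@H]2C=C[C@]1(C)O2.CCOC(=O)[C@@H]1C(=C)[C@@H]2C=C[C@@]1(C)O2
F2 | step 1 | (1R,2R,4S)-1-methyl-3-methylidene-7-oxabicyclo[2.2.1]hept-5-ene-2-carboxylic acid | OC(=O)[C@@H]1C(=C)[C@@H]2C=C[C@@]1(C)O2
F3 | step 12 | (3S)-5-[(1S,2S,3S,4R)-3-[(3R)-4-chloro-3-hydroxy-4-methylpentyl]-1,3-dimethyl-7-oxabicyclo[2.2.1]heptan-2-yl]-3-methylpent-1-en-3-ol | C=C[C@@](C)(O)CC[C@H]1[C@](C)(CC[C@@H](O)C(C)(C)Cl)[C@H]2CC[C@]1(C)O2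
F4 | step 9 | 9-{2-[(1S,2S,3S,4R)-1,3-dimethyl-3-(4-methylpent-3-en-1-yl)-7-oxabicyclo[2.2.1]heptan-2-yl]ethyl}-9-borabicyclo[3.3.1]nonane | C1CCC2CCCC1B2CC[C@H]3[C@](C)(CCC=C(C)C)[C@H]4CC[C@]3(C)O4
F5 | step 9 | (2E)-5-[(1S,2S,3S,4R)-1,3-dimethyl-3-(4-methylpent-3-en-1-yl)-7-oxabicyclo[2.2.1]heptan-2-yl]-3-methylpent-2-en-1-ol | OC/C=C(\C)CC[C@H]1[C@](C)(CCC=C(C)C)[C@H]2CC[C@]1(C)O2
F6 | step 9 | (2S,3S)-2,3-epoxide of F5 (epoxy alcohol) | OC[C@@H]1O[C@@]1(C)CC[C@H]2[C@](C)(CCC=C(C)C)[C@H]3CC[C@]2(C)O3
F7 | step 9 | primary iodide of F6 (epoxide configuration unchanged) | IC[C@@H]1O[C@@]1(C)CC[C@H]2[C@](C)(CCC=C(C)C)[C@H]3CC[C@]2(C)O3
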